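- Count the enzyme.

common to all: solid substrate 0.15 M; enzyme 30 µM; time 50 s
- midnight: impurity 15 µM
- dusk: impurity 40 µM
- dawn: impurity 120 µM

- solid, in amounts per volume of the solution: solid substrate
- at the start none of the solid substrate is in solution
- "hardly changes" means that all values lie within two and a half points (for a concentration: within two and a half percent of the largest)
- run time (midnight): 50 s

- [target] at the end for midnight, dusk, dawn, in this order
- how that number moves from the first to the last of them (falls all the way / hardly changes / rises all the way / rises, then falls / falls, then rises)

    solid substrate ⇌ starting material, rate k1*(cs1 - [starting material]) while solid is left; crystals form when [starting material] > cs1 (cs1 = 0.054 M, k1 = 0.096 s⁻¹)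
    starting material + enzyme → target + enzyme, rate k2*[starting material]*[enzyme]/(1 + ([starting material]/Km2)) (Km2 = 0.12 M, k2 = 85000 M⁻¹ s⁻¹)
    enzyme + impurity → spent catalyst (k3 = 39000 M⁻¹ s⁻¹)

- I work with two amounts, the charges of enzyme and impurity, since each impurity takes one enzyme and at midnight this kill lasts about 0.855 s, far shorter than the run of 50 s.
- At midnight I reckon 50.0% for the survivor share, one minus the smaller charge over the larger, the fraction of the larger partner that outlives the kill; impurity is the limiting reagent there, so c(enzyme) stays at 15.0 µM.
- At midnight that enzyme gives starting material a first-order loss constant of 1.27 s⁻¹, larger than the dissolving coefficient 0.096 s⁻¹, so I take dissolving as the rate-limiting step, with a feed of 0.00518 M s⁻¹.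
- At that feed the midnight solid needs 28.9 s, less than the run, so I commit to c(target) = 150 mM at midnight.
- At dusk and dawn the impurity charge is the larger, so the survivor share passes to impurity and c(target) stops growing with the kill.
- That kill starts faster at dawn than at dusk, at 4.68 s⁻¹ against 1.56 s⁻¹ per enzyme.
- At dusk the tail of the kill runs at 0.390 s⁻¹, slower than the 2.55 s⁻¹ at which the charged enzyme consumes starting material, so I let the feed pass into target for the lifetime of that tail, and c(target) comes to about 13.3 mM.
- At dawn the kill at mean impurity runs at 4.09 s⁻¹, faster than that consumption, so I let starting material build up as feed times time under a dying enzyme, and c(target) comes to about 0.788 mM.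
- Set side by side, my three figures give a row that falls all the way.
- The forecast gives 0.15 M, 0.0138 M and 7.500 × 10⁻⁴ M, falls all the way, holding that “the impurity exceeds the enzyme and kills it within seconds or less”.
- The simulation gives 0.150 M, 0.0137 M and 7.15 × 10⁻⁴ M: falls all the way.

- At midnight the half-life of enzyme by its loss to spent catalyst is 340 min at 15.5 s, far longer than the run of 50 s, and enzyme holds 50.0% of the catalyst at 15.0 s and 50.0% at 50.0 s, which is the survivor share 50.0%. At dusk the same share, taken on impurity, comes to 25.0%, and the impurity left of its own charge at 50.0 s is 25%.

(All constants are those of an exercise; the rest is arithmetic.)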